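The route makes the C4–C4a bond last among the ring bonds. Ring A is carried as a phloroglucinol tris-ether in which both carbons that lie between two oxygens, C4a and C6, bear iodine, and O1 already holds the (S)-configured C2 (set by asymmetric ketone reduction, then Mitsunobu inversion) with a C3–C4 Weinreb amide arm. Double iodine–lithium exchange then does two things in one flask: the C4a–Li, the only one ortho to O1, attacks the amide and closes ring C, and the surviving C6–Li, held between the O5 and O7 acetals, is prenylated, while the tetrahedral Weinreb adduct masks the C4 ketone. Acid removes the three MOM groups.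

Key step: step 8

Remark on the chemistry: C2 of the target is (S) (priorities O1 > C1′ > C3 > H), so the carbinol precursor has to be (R) and is inverted once.

Step 1
Reactants: 1 2,4,6-trihydroxybenzaldehyde
Product: 2 2-hydroxy-4,6-bis(methoxymethoxy)benzaldehyde
Conditions: MOMCl (2.2 equiv), i-Pr2NEt (3 equiv), CH2Cl2, 0 °C to rt
Reagents that add atoms: chloromethyl methyl ether (MOMCl), COCCl
Why: O-alkylation of the phenols in which the 4-OH and one ortho OH react, while the second ortho OH is held in a hydrogen bond to the formyl group and should stay free (chelation-controlled selective bis-protection).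

Step 2
Reactants: 2 2-hydroxy-4,6-bis(methoxymethoxy)benzaldehyde
Product: 4 3,5-bis(methoxymethoxy)-2-methylphenol, via aryl ethyl carbonate 3 (not isolated)
Conditions: ClCO2Et (1.2 equiv), Et3N, THF, 0 °C; then NaBH4 (4 equiv), H2O, 0 °C to rt
Reagents that add atoms: ethyl chloroformate, CCOC(=O)Cl (its atoms stay in intermediate 3 only)
Why: One-pot reductive deoxygenation of a salicylaldehyde, in which NaBH4 reduces the formyl group of 3, the benzylic alkoxide takes over the carbonate, an ortho-quinone methide is expelled and reduced by a second hydride to the cresol; the basic medium spares the MOM acetals.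

Step 3
Reactants: 5 methyl 4-hydroxybenzoate
Product: 6 methyl 4-(methoxymethoxy)benzoate
Conditions: MOMCl (1.3 equiv), i-Pr2NEt, CH2Cl2, 0 °C to rt
Reagents that add atoms: chloromethyl methyl ether (MOMCl), COCCl
Why: Routine protection of a phenol as its MOM ether, which is stable to the enolate, transfer hydrogenation, Mitsunobu, iodination and organolithium steps that follow and leaves with the other two MOM groups at the end.

Step 4
Reactants: 6 methyl 4-(methoxymethoxy)benzoate; 7 N-methoxy-N-methylacetamide
Product: 9 N-methoxy-3-[4-(methoxymethoxy)phenyl]-N-methyl-3-oxopropanamide, via lithium amide enolate 8 (not isolated)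
Conditions: 7 (2.3 equiv), LiN(i-Pr)2 (2.3 equiv), THF, −78 °C; then 6, −78 to −20 °C; aq. NH4Cl
Reagents that add atoms: lithium diisopropylamide, CC(C)N([Li])C(C)C (lithium of intermediate 8 only)
Why: Crossed Claisen condensation of the amide enolate 8 with a benzoate that cannot enolize; the β-keto amide is held as its enolate until work-up, hence two equivalents of 8.

Step 5
Reactants: 9 N-methoxy-3-[4-(methoxymethoxy)phenyl]-N-methyl-3-oxopropanamide
Product: 10 (3R)-3-hydroxy-N-methoxy-3-[4-(methoxymethoxy)phenyl]-N-methylpropanamide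
Conditions: RuCl[(R,R)-TsDPEN](p-cymene) (1 mol %), HCO2H/Et3N (5:2), DMF, 30 °C
Reagents that add atoms: none
Why: Noyori asymmetric transfer hydrogenation of an aryl ketone, in which the (R,R)-ligand should deliver hydride to the face that gives the (R)-benzylic alcohol, in the same sense as with acetophenone (aryl group recognized by its CH–π contact with the cymene ligand).

Step 6
Reactants: 4 3,5-bis(methoxymethoxy)-2-methylphenol; 10 (3R)-3-hydroxy-N-methoxy-3-[4-(methoxymethoxy)phenyl]-N-methylpropanamide
Product: 11 (3S)-3-[3,5-bis(methoxymethoxy)-2-methylphenoxy]-N-methoxy-3-[4-(methoxymethoxy)phenyl]-N-methylpropanamide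
Conditions: PPh3 (1.5 equiv), DIAD (1.5 equiv), toluene, −10 °C to rt
Reagents that add atoms: none
Why: Mitsunobu etherification with SN2 inversion at the benzylic carbinol, which turns (R)-10 into the (S)-aryl ether and so sets the O1–C2 bond and the configuration of C2; low temperature, a non-polar solvent and the inductive pull of the β-amide should hold back ionization, and the amide (less acidic than an ester) should hold back dehydration.

Step 7
Reactants: 11 (3S)-3-[3,5-bis(methoxymethoxy)-2-methylphenoxy]-N-methoxy-3-[4-(methoxymethoxy)phenyl]-N-methylpropanamide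
Product: 12 (3S)-3-[2,4-diiodo-3,5-bis(methoxymethoxy)-6-methylphenoxy]-N-methoxy-3-[4-(methoxymethoxy)phenyl]-N-methylpropanamide
Conditions: NIS (2.4 equiv), MeCN, 0 °C to rt, dark
Reagents that add atoms: N-iodosuccinimide, O=C1CCC(=O)N1I
Why: Electrophilic aromatic iodination in which both free carbons of the trioxygenated ring are ortho or para to all three oxygens, so exhaustive iodination needs no regiocontrol, while the ring of the 4-(methoxymethoxy)phenyl group (one donor only) should not react without acid.

Step 8
Reactants: 12 (3S)-3-[2,4-diiodo-3,5-bis(methoxymethoxy)-6-methylphenoxy]-N-methoxy-3-[4-(methoxymethoxy)phenyl]-N-methylpropanamide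
Product: 15 (2S)-5,7-bis(methoxymethoxy)-2-[4-(methoxymethoxy)phenyl]-8-methyl-6-(3-methylbut-2-en-1-yl)-2,3-dihydro-4H-chromen-4-one, via 6-lithio hemiaminal alkoxide 13 (not isolated), via 6-prenyl hemiaminal alkoxide 14 (not isolated)
Conditions: t-BuLi (4.3 equiv), THF, −78 °C, 20 min; then CuBr·SMe2 (10 mol %), prenyl bromide (1.5 equiv), −78 to −20 °C; sat. aq. NH4Cl
Reagents that add atoms: 1-bromo-3-methylbut-2-ene (prenyl bromide), CC(C)=CCBr; tert-butyllithium, CC(C)(C)[Li] (lithium of intermediates 13 and 14 only)
Why: Two iodine–lithium exchanges (the second equivalent of t-BuLi per iodine destroys t-BuI) should run far faster than attack of the alkyllithium on the amide; the aryllithium at C4a then adds to the tethered N-methoxy-N-methylamide in a 6-exo-trig closure of ring C (the C4–C4a bond) to give the lithium chelate 13, which cannot collapse, enolize or expel O1 by β-elimination before the quench. The closest known reaction type is the Parham cyclization (acylation of an aryl halide onto a Weinreb amide through halogen–metal exchange), telescoped here with the standard copper-catalysed allylation of an aryllithium. Site selectivity needs no reagent control: both C–Li bonds form, but only C4a, ortho to O1, can reach the amide through a six-membered transition state, whereas the C6–Li, para to O1 and chelated by the O5 and O7 acetals, persists at −78 °C and is then alkylated by prenyl bromide at its primary carbon (SN2, favoured by copper catalysis and the hindered γ-carbon) to give 14. No new stereocentre survives the step: C4 of 13 and 14 is tetrahedral only until work-up, and C2 carries no acidic hydrogen and is untouched. The chemoselectivity needed (exchange and acylation before proton transfer from C3–H2) is secured by the use of iodide, by −78 °C and by the intramolecular nature of the acylation.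

Step 9
Reactants: 15 (2S)-5,7-bis(methoxymethoxy)-2-[4-(methoxymethoxy)phenyl]-8-methyl-6-(3-methylbut-2-en-1-yl)-2,3-dihydro-4H-chromen-4-one
Product: 16 (2S)-5,7-dihydroxy-2-(4-hydroxyphenyl)-8-methyl-6-(3-methylbut-2-en-1-yl)-2,3-dihydro-4H-chromen-4-one (5,7,4'-trihydroxy-8-methyl-6-prenylflavanone)
Conditions: 3 M HCl, MeOH, 40 °C, short reaction time
Reagents that add atoms: none
Why: Acid-catalysed acetal exchange to methanol should remove all three MOM groups (the chelated 5-OH first), and moderate temperature and short time are chosen to avoid acid-induced addition of O5 or O7 to the prenyl double bond and opening of ring C at C2.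

Compound list
1 | 2,4,6-trihydroxybenzaldehyde | O=Cc1c(O)cc(O)cc1O | starting material
2 | 2-hydroxy-4,6-bis(methoxymethoxy)benzaldehyde | COCOc1cc(O)c(C=O)c(OCOC)c1 | intermediate
3 | ethyl 2-formyl-3,5-bis(methoxymethoxy)phenyl carbonate | CCOC(=O)Oc1cc(OCOC)cc(OCOC)c1C=O | intermediate (not isolated)
4 | 3,5-bis(methoxymethoxy)-2-methylphenol | Cc1c(O)cc(OCOC)cc1OCOC | intermediate
5 | methyl 4-hydroxybenzoate | COC(=O)c1ccc(O)cc1 | starting material
6 | methyl 4-(methoxymethoxy)benzoate | COCOc1ccc(cc1)C(=O)OC | intermediate
7 | N-methoxy-N-methylacetamide | CC(=O)N(C)OC | starting material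
8 | lithium 1-[methoxy(methyl)amino]ethen-1-olate (lithium enolate of 7) | [Li]OC(=C)N(C)OC | intermediate (not isolated)
9 | N-methoxy-3-[4-(methoxymethoxy)phenyl]-N-methyl-3-oxopropanamide | COCOc1ccc(cc1)C(=O)CC(=O)N(C)OC | intermediate
10 | (3R)-3-hydroxy-N-methoxy-3-[4-(methoxymethoxy)phenyl]-N-methylpropanamide | CON(C)C(=O)C[C@@H](O)c1ccc(OCOC)cc1 | intermediate
11 | (3S)-3-[3,5-bis(methoxymethoxy)-2-methylphenoxy]-N-methoxy-3-[4-(methoxymethoxy)phenyl]-N-methylpropanamide | CON(C)C(=O)C[C@@H](c1ccc(OCOC)cc1)Oc1cc(OCOC)cc(OCOC)c1C | intermediate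
12 | (3S)-3-[2,4-diiodo-3,5-bis(methoxymethoxy)-6-methylphenoxy]-N-methoxy-3-[4-(methoxymethoxy)phenyl]-N-methylpropanamide | CON(C)C(=O)C[C@@H](c1ccc(OCOC)cc1)Oc1c(I)c(OCOC)c(I)c(OCOC)c1C | intermediate
13 | lithium (2S)-6-lithio-4-[methoxy(methyl)amino]-5,7-bis(methoxymethoxy)-2-[4-(methoxymethoxy)phenyl]-8-methyl-3,4-dihydro-2H-chromen-4-olate (C4 not defined) | [Li]c1c(OCOC)c(C)c2c(c1OCOC)C(O[Li])(N(C)OC)C[C@@H](c1ccc(OCOC)cc1)O2 | intermediate (not isolated)
14 | lithium (2S)-4-[methoxy(methyl)amino]-5,7-bis(methoxymethoxy)-2-[4-(methoxymethoxy)phenyl]-8-methyl-6-(3-methylbut-2-en-1-yl)-3,4-dihydro-2H-chromen-4-olate (C4 not defined) | CC(C)=CCc1c(OCOC)c(C)c2c(c1OCOC)C(O[Li])(N(C)OC)C[C@@H](c1ccc(OCOC)cc1)O2 | intermediate (not isolated)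
15 | (2S)-5,7-bis(methoxymethoxy)-2-[4-(methoxymethoxy)phenyl]-8-methyl-6-(3-methylbut-2-en-1-yl)-2,3-dihydro-4H-chromen-4-one | CC(C)=CCc1c(OCOC)c(C)c2c(c1OCOC)C(=O)C[C@@H](c1ccc(OCOC)cc1)O2 | intermediate
16 | (2S)-5,7-dihydroxy-2-(4-hydroxyphenyl)-8-methyl-6-(3-methylbut-2-en-1-yl)-2,3-dihydro-4H-chromen-4-one | CC(C)=CCc1c(O)c(C)c2c(c1O)C(=O)C[C@@H](c1ccc(O)cc1)O2 | target

Total step count: 9 (steps 1–2 for the ring A piece, steps 3–5 for the ring B/C3–C4 piece, steps 6–9 after their union).
Longest linear sequence: 7 steps (steps 3, 4, 5, 6, 7, 8, 9).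

Steps most likely to fail

Step 8. An aryllithium may take a proton from C3–H2 (α to the amide), after which the amide enolate expels the ring A phenoxide by β-elimination; the alkyllithium may add to the amide before exchange is complete; or the second aryllithium may be protonated before it is alkylated. The fallback closes the same C4–C4a bond from the electrophilic side, with no carbanion in the flask, and sets out from 11. i-Bu2AlH (THF, −78 °C) should stop at the aldehyde (3S)-3-[3,5-bis(methoxymethoxy)-2-methylphenoxy]-3-[4-(methoxymethoxy)phenyl]propanal F1. Pinnick oxidation (NaClO2, NaH2PO4, 2-methylbut-2-ene, t-BuOH/H2O) should give (3S)-3-[3,5-bis(methoxymethoxy)-2-methylphenoxy]-3-[4-(methoxymethoxy)phenyl]propanoic acid F2. (CF3CO)2O in CH2Cl2 at 0 °C forms the mixed anhydride, which should acylate the trioxygenated ring at the only free carbon ortho to O1 (intramolecular Friedel–Crafts acylation) to give (2S)-5,7-bis(methoxymethoxy)-2-[4-(methoxymethoxy)phenyl]-8-methyl-2,3-dihydro-4H-chromen-4-one F3. NIS should then iodinate the last free carbon of ring A to give (2S)-6-iodo-5,7-bis(methoxymethoxy)-2-[4-(methoxymethoxy)phenyl]-8-methyl-2,3-dihydro-4H-chromen-4-one F4. Stille coupling with tributyl(3-methylbut-2-en-1-yl)stannane (Pd(PPh3)4, DMF, 80 °C) installs the prenyl group and comes back to the route at 15.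

Step 6. The p-alkoxybenzylic oxyphosphonium ion may ionize before the phenoxide attacks, which lowers the stereochemical fidelity of the substitution, or it may lose a proton from the carbon α to the amide and dehydrate. The fallback gives up the stereospecific substitution as the only source of optical purity. It sets out from 11: the ether of lowered enantiomeric purity is carried through steps 7 and 8 unchanged, and the enantiomers are separated by preparative chromatography on a polysaccharide chiral stationary phase at 15, which has no free phenol and should not racemize on the column. It comes back to the route at 15 and makes no new compound (F0).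

Step 9. Under the acid needed to cleave the acetals, O5 or O7 may add to the protonated prenyl double bond (closure to a 2,2-dimethylchroman), and prolonged acid may open ring C at O1–C2 and erode the configuration. The fallback keeps the side chain as an allyl group, which does not ionize in acid, and makes the prenyl group last. It sets out from 12: step 8 is run with allyl bromide in place of prenyl bromide to give (2S)-5,7-bis(methoxymethoxy)-2-[4-(methoxymethoxy)phenyl]-8-methyl-6-(prop-2-en-1-yl)-2,3-dihydro-4H-chromen-4-one F5. HCl/MeOH should give (2S)-5,7-dihydroxy-2-(4-hydroxyphenyl)-8-methyl-6-(prop-2-en-1-yl)-2,3-dihydro-4H-chromen-4-one F6. Olefin cross-metathesis with 2-methylbut-2-ene (co-solvent) and the second-generation Grubbs catalyst RuCl2(H2IMes)(PCy3)(=CHPh) in CH2Cl2 at 40 °C comes back to the route at 16.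

Further compounds
F1 | step 8 | (3S)-3-[3,5-bis(methoxymethoxy)-2-methylphenoxy]-3-[4-(methoxymethoxy)phenyl]propanal | O=CC[C@@H](c1ccc(OCOC)cc1)Oc1cc(OCOC)cc(OCOC)c1C
F2 | step 8 | (3S)-3-[3,5-bis(methoxymethoxy)-2-methylphenoxy]-3-[4-(methoxymethoxy)phenyl]propanoic acid | OC(=O)C[C@@H](c1ccc(OCOC)cc1)Oc1cc(OCOC)cc(OCOC)c1C
F3 | step 8 | (2S)-5,7-bis(methoxymethoxy)-2-[4-(methoxymethoxy)phenyl]-8-methyl-2,3-dihydro-4H-chromen-4-one | c1c(OCOC)c(C)c2c(c1OCOC)C(=O)C[C@@H](c1ccc(OCOC)cc1)O2
F4 | step 8 | (2S)-6-iodo-5,7-bis(methoxymethoxy)-2-[4-(methoxymethoxy)phenyl]-8-methyl-2,3-dihydro-4H-chromen-4-one | Ic1c(OCOC)c(C)c2c(c1OCOC)C(=O)C[C@@H](c1ccc(OCOC)cc1)O2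
F0 | step 6 | none | none
F5 | step 9 | (2S)-5,7-bis(methoxymethoxy)-2-[4-(methoxymethoxy)phenyl]-8-methyl-6-(prop-2-en-1-yl)-2,3-dihydro-4H-chromen-4-one | C=CCc1c(OCOC)c(C)c2c(c1OCOC)C(=O)C[C@@H](c1ccc(OCOC)cc1)O2
F6 | step 9 | (2S)-5,7-dihydroxy-2-(4-hydroxyphenyl)-8-methyl-6-(prop-2-en-1-yl)-2,3-dihydro-4H-chromen-4-one | C=CCc1c(O)c(C)c2c(c1O)C(=O)C[C@@H](c1ccc(O)cc1)O2
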